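(The readings were generated by integration with constants of no real substance; the scatter is artificial.)

Write the balance of G, the limiting reagent, charged below X.

| flask | X | G | L | remark | time |
|---|---|---|---|---|---|
| east | 0.16 M | 0.112 M | 0.016 M | run made earlier |  |
| south | 0.32 M | 0.112 M | 0.016 M | run made earlier |  |
| dawn | 0.16 M (fed, over 8.0 h) | 0.112 M | 0.0160 M | all else is in the flask from the start; the feed brings no volume worth counting | 10 h |
| autumn | 0.16 M | 0.112 M (fed, over 8.0 h) | 0.0160 M | all else is in the flask from the start; the feed brings no volume worth counting | 10 h |
| dusk | 0.16 M | 0.112 M (in portions, 2, over 8.0 h) | 0.0160 M | first portion at the start, last at 8.0 h | 10 h |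
| summer | 0.16 M | 0.112 M | 0.0160 M | everything together at the start | 10 h |

| run | time / h | J / % | X / % |
|---|---|---|---|
| east | 0.500 | 26 | 46 |
| east | 0.833 | 24 | 32 |
| east | 1.50 | 18 | 17 |
| east | 3.00 | 14 | 12 |
| east | 6.00 | 8 | 8 |
| south | 0.667 | 9 | 50 |
| south | 1.33 | 1 | 42 |
| south | 2.00 | 0 | 38 |
| south | 2.50 | 1 | 40 |
| south | 3.00 | 0 | 43 |

(readings scatter by 2 percentage points)

- the analysis behind the earlier runs scatters by 2 percentage points, standard deviation

* the best flask by amount of J, in percent of the X charged; "all alike" if 1.5 percentage points covers them all (dawn / autumn / dusk / summer / all alike)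
* amount of J at the end, in percent of the X charged, dawn
* amount of J at the end, in percent of the X charged, autumn
* amount of J at the end, in percent of the X charged, dusk
* amount of J at the end, in percent of the X charged, summer

X falls faster than J rises, so read a second step: J meets X and gives a dead product. Every G delivered as J costs one X, and every J destroyed costs another. Count as delivered the G that has become J, whether that J still stands or not. Once the X is in the flask:

J − X = 2 × delivered − X charged

Name the clearing ceiling, the X that the whole G charge can clear at two X per G:

ceiling = 2 × 0.112 M = 0.224 M

Solve the first extreme with no G wasted. J − X is then 40.0% of the X charged, and that is the J left when X reaches zero.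

Take the second extreme from the east run. At 6.00 h, J and X both read 8%, so delivered reads 0.0800 M, and 0.0320 M of G is wasted. J and X then fall together.

Test the ceiling on the south run. Its X charge stands above the ceiling, so J must fall away while at least 30.0% of the X stays. At 2.00 h the readings are J 0% and X 38%. South's delivered reads 0.0992 M, so it wasted 0.0128 M of G, less than east.

Place the flasks from this. Summer is east carried on, so it sits near the second extreme, with little J. Dawn starts poor in X, so expect more waste, J near zero and X left over. I put dusk first, since its last portion comes late.

The forecast differs on the best flask: it names autumn, with dawn 0.3%, autumn 9.5%, dusk 9% and summer 5.3%, and says “Autumn versus dusk is nearly tied”.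

The flasks give dawn 0.169%, autumn 6.33%, dusk 10.2% and summer 6.70%, so dusk is best.

    X + G → J + Z (k = 0.00530 M⁻¹ s⁻¹)
    X + J → E (k = 0.00440 M⁻¹ s⁻¹)
    G + L → D (k = 0.00770 M⁻¹ s⁻¹)
    G → Q (k = 7.20 × 10⁻⁵ s⁻¹)

Z counts delivered G. Dusk holds 0.0779 M of it at 10.0 h, so the ceiling less twice the waste puts J − X at −2.6 percentage points, and J stands at 10.2% beside X at 12.7%. The step from X + J to E is the main reason J stays this low: without it, dusk gives 55.5%. Left ten times as long, dusk gives 0.996%.

Take the dawn flask with 0.64 M of X. That charge stands above the ceiling, so J must fall away and at least 65.0% of the X stays. That flask gives J 0% and X 78.6%.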